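**Retrosynthetic overview**
1. Target ⇒ luteone. Disconnect the tertiary C–O bond of the side chain: Markovnikov H/OH addition across the prenyl C=C, done last on the free tetraphenol.
2. Luteone ⇒ 3-prenyl-pentahydroxydeoxybenzoin + one C1 unit. Disconnect O1–C2 of the pyranone: aryl-OH addition–elimination on an enaminone.
3. Prenyl-deoxybenzoin ⇒ symmetric pentahydroxydeoxybenzoin + prenyl bromide. Phenolate C-alkylation; C3 and C5 are equivalent, so one isomer forms.
4. Deoxybenzoin ⇒ phloroglucinol + 2,4-dihydroxyphenylacetic acid (Friedel–Crafts acylation).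
5. Ring order: rings A and B are bought. Ring C (pyranone) is the only ring formed (step 3). No protecting groups.

Assumption: the SMILES is taken as authoritative (luteone hydrate, 6-(3-hydroxy-3-methylbutyl)-2',4',5,7-tetrahydroxyisoflavone); it has no stereocentre and no stereogenic double bond, so no enantiocontrol is needed.

**Route**

Step 1
Reactants: 1 phloroglucinol (benzene-1,3,5-triol); 2 2,4-dihydroxyphenylacetic acid
Product: 3 2-(2,4-dihydroxyphenyl)-1-(2,4,6-trihydroxyphenyl)ethan-1-one
Conditions: 1 (1.3 equiv), BF3·OEt2 (solvent), 65 °C, 2 h, Ar; aq. work-up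
Reagents that add atoms: none
Why: BF3-mediated Friedel–Crafts acylation: phloroglucinol is by far the most nucleophilic arene present (slight excess outcompetes the resorcinol ring of 2), its three positions are equivalent, and the product is a doubly hydrogen-bonded vinylogous-acid ketone, too deactivated for a second acylation and only slowly attacked by the 2'-OH at ≤65 °C.

Step 2
Reactants: 3 2-(2,4-dihydroxyphenyl)-1-(2,4,6-trihydroxyphenyl)ethan-1-one; 4 prenyl bromide (1-bromo-3-methylbut-2-ene)
Product: 5 2-(2,4-dihydroxyphenyl)-1-[2,4,6-trihydroxy-3-(3-methylbut-2-en-1-yl)phenyl]ethan-1-one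
Conditions: KOH (1.05 equiv), 4 (0.95 equiv), H2O–MeOH 4:1, 0 °C, Ar, 3 h
Reagents that add atoms: none
Why: Phenolate C-alkylation (nuclear prenylation of an acylphloroglucinol): one equivalent of base ionises only the vinylogous-acid 4-OH (pKa about 8 against about 9.5 for the B-ring resorcinol), the protic medium shields oxygen and sends the soft allylic bromide to ring carbon, C3 and C5 are equivalent so one regioisomer forms, and the sub-stoichiometric bromide limits diprenylation.

Step 3
Reactants: 5 2-(2,4-dihydroxyphenyl)-1-[2,4,6-trihydroxy-3-(3-methylbut-2-en-1-yl)phenyl]ethan-1-one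
Product: 7 luteone [5,7,2',4'-tetrahydroxy-6-(3-methylbut-2-en-1-yl)isoflavone], via enaminone 6 (not isolated)
Conditions: Me2NCH(OMe)2 (1.6 equiv), THF, 60 °C, 3 h; SiO2 chromatography
Reagents that add atoms: N,N-dimethylformamide dimethyl acetal, COC(OC)N(C)C
Why: DMF-DMA enaminone isoflavone synthesis: the activated CH2 condenses to 6 and an ortho-OH closes by 6-endo-trig addition–elimination (loss of HNMe2, forming O1–C2); the unhindered OH para to the prenyl group attacks while the prenyl-buttressed OH stays hydrogen-bonded to the C=O, so the 6-prenyl isomer should dominate (about 3:1, minor 8-prenyl isomer removed on silica); closure by the 2'-OH would be disfavoured 5-endo-trig, and the neutral medium spares the prenyl group.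

Step 4
Reactants: 7 luteone
Product: 9 luteone hydrate [5,7,2',4'-tetrahydroxy-6-(3-hydroxy-3-methylbutyl)isoflavone], via tertiary hydroperoxide 8 (not isolated)
Conditions: Mn(OAc)3·2H2O (10 mol %), 2,2,6,6-tetramethylheptane-3,5-dione (Hdpm, 10 mol %), PhSiH3 (2.5 equiv), O2 (1 atm), i-PrOH–THF 3:1, 0 °C → rt, 6 h
Reagents that add atoms: dioxygen, O=O
Why: Proposed new method: substrate-ligated MHAT Markovnikov hydration – the peri 5-OH/4-C=O unit of 7 is a β-ketophenolate that fills the open diketonate site of the in situ Mn(III)(dpm) catalyst; PhSiH3/i-PrOH converts this chelate into a Mn–H next to the 6-prenyl group, which passes H• to C-2'' through a seven-membered transition state; the tertiary C-3'' radical is caught by O2 (about 10^9 M^-1 s^-1) before it can be oxidised to the cation that would close to the chroman, and hydroperoxide 8 is reduced by silane to the alcohol; the chelated metal cannot reach the s-trans-locked C2=C3 bond, and resorcinol-type phenols (no catechol or hydroquinone) resist Mn(III)/O2; the closest known reaction type is the Mukaiyama hydration (Mn(dpm)3 or Co(acac)2, PhSiH3, O2), not yet run with the substrate as the ligand or on a free o,o'-dihydroxy-prenylarene; no stereocentre is formed.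

**Compound list**
1 | phloroglucinol | Oc1cc(O)cc(O)c1 | starting material
2 | 2,4-dihydroxyphenylacetic acid | OC(=O)Cc1ccc(O)cc1O | starting material
3 | 2-(2,4-dihydroxyphenyl)-1-(2,4,6-trihydroxyphenyl)ethan-1-one | O=C(Cc1ccc(O)cc1O)c1c(O)cc(O)cc1O | intermediate
4 | prenyl bromide (1-bromo-3-methylbut-2-ene) | CC(C)=CCBr | starting material
5 | 2-(2,4-dihydroxyphenyl)-1-[2,4,6-trihydroxy-3-(3-methylbut-2-en-1-yl)phenyl]ethan-1-one | CC(C)=CCc1c(O)cc(O)c(C(=O)Cc2ccc(O)cc2O)c1O | intermediate
6 | enaminone, 2-(2,4-dihydroxyphenyl)-3-(dimethylamino)-1-[2,4,6-trihydroxy-3-(3-methylbut-2-en-1-yl)phenyl]prop-2-en-1-one (push–pull alkene, E/Z not fixed, not isolated) | CC(C)=CCc1c(O)cc(O)c(C(=O)C(=CN(C)C)c2ccc(O)cc2O)c1O | intermediate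
7 | luteone | CC(C)=CCc1c(O)cc2occ(-c3ccc(O)cc3O)c(=O)c2c1O | intermediate
8 | tertiary hydroperoxide, 6-(3-hydroperoxy-3-methylbutyl)-5,7,2',4'-tetrahydroxyisoflavone (not isolated) | CC(C)(OO)CCc1c(O)cc2occ(-c3ccc(O)cc3O)c(=O)c2c1O | intermediate
9 | luteone hydrate (achiral) | CC(C)(O)CCc1c(O)cc2occ(-c3ccc(O)cc3O)c(=O)c2c1O | target

**Totals**
Total step count: 4, with no protecting-group operations. Longest linear sequence: 4 (1 → 3 → 5 → 7 → 9).

**Three steps most likely to fail**

Step 4 (the proposed new step). The polyphenol may sequester or reduce the manganese. Mn–H may also deliver H• to C2=C3 of the chromone. Phenoxyl side reactions may take over.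

The fallback uses known chemistry, sets out from 7 and comes back at 9. It replaces the radical hydration with an ionic one on a masked substrate.
- Ac2O/pyridine/DMAP gives luteone tetraacetate F1, in which no phenol can add to the side chain.
- Textbook oxymercuration (Hg(OAc)2, THF–H2O, rt) gives the 3''-hydroxy-2''-(acetoxymercurio) adduct F2 (racemic at C-2'', not isolated).
- Brief NaBH4 treatment at 0 °C demercurates this to luteone hydrate tetraacetate F3.
- K2CO3 in MeOH at 0 °C removes the four acetates to give 9.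

Step 3. The 6-/8-prenyl ratio rests only on sterics and hydrogen bonding. It could fall towards 1:1, and DMF-DMA may O-methylate the acidic 7-OH.

The fallback sets out from 3 and comes back at 7. It replaces steps 2 and 3 and fixes the regiochemistry by leaving a single free ortho-OH.
- MOMCl (4.3 equiv)/i-Pr2NEt leaves only one chelated OH free, giving 1-[2-hydroxy-4,6-bis(methoxymethoxy)phenyl]-2-[2,4-bis(methoxymethoxy)phenyl]ethanone F4.
- Mitsunobu reaction with prenol (DIAD, PPh3) gives the aryl prenyl ether F5.
- Heating in N,N-diethylaniline at 200 °C triggers a para-Claisen–Cope sequence. The prenyl group lands para to the liberated OH, between the two MOM ethers, giving phenol F6.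
- DMF-DMA in toluene at 95 °C passes through the MOM-protected enaminone F7. This can close only through that single OH, giving luteone tetra-MOM ether F8.
- Dilute HCl in MeOH at 40 °C releases 7.

Step 1. Under BF3 the free 2'-OH of 3 may attack the ketone and dehydrate to a 2-arylbenzofuran. The resorcinol ring of 2 may also self-acylate.

The fallback sets out from 1 and comes back at 3. It keeps the ketone locked inside a pyranone while the B-ring phenols are unveiled.
- 1 and bought 2,4-dimethoxyphenylacetic acid (COc1ccc(CC(=O)O)c(OC)c1) in BF3·OEt2 give 2-(2,4-dimethoxyphenyl)-1-(2,4,6-trihydroxyphenyl)ethanone F9 (not isolated).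
- Adding DMF/MsCl to the same pot gives 5,7-dihydroxy-2',4'-dimethoxyisoflavone F10.
- BBr3 (CH2Cl2, −78 °C → rt) gives 2'-hydroxygenistein F11.
- Classical mild alkaline ring opening and deformylation (5% aq. KOH, N2, 70 °C) then delivers 3 under basic conditions, where cyclodehydration does not occur.

**Further compounds**
F1 | step 4 | luteone tetraacetate | CC(C)=CCc1c(OC(C)=O)cc2occ(-c3ccc(OC(C)=O)cc3OC(C)=O)c(=O)c2c1OC(C)=O
F2 | step 4 | 3''-hydroxy-2''-(acetoxymercurio) adduct of luteone tetraacetate (racemic) | CC(C)(O)C([Hg]OC(C)=O)Cc1c(OC(C)=O)cc2occ(-c3ccc(OC(C)=O)cc3OC(C)=O)c(=O)c2c1OC(C)=O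
F3 | step 4 | luteone hydrate tetraacetate | CC(C)(O)CCc1c(OC(C)=O)cc2occ(-c3ccc(OC(C)=O)cc3OC(C)=O)c(=O)c2c1OC(C)=O
F4 | step 3 | 1-[2-hydroxy-4,6-bis(methoxymethoxy)phenyl]-2-[2,4-bis(methoxymethoxy)phenyl]ethanone | COCOc1ccc(CC(=O)c2c(O)cc(OCOC)cc2OCOC)c(OCOC)c1
F5 | step 3 | aryl prenyl ether of F4 | COCOc1ccc(CC(=O)c2c(OCC=C(C)C)cc(OCOC)cc2OCOC)c(OCOC)c1
F6 | step 3 | 1-[6-hydroxy-2,4-bis(methoxymethoxy)-3-(3-methylbut-2-en-1-yl)phenyl]-2-[2,4-bis(methoxymethoxy)phenyl]ethanone | COCOc1ccc(CC(=O)c2c(O)cc(OCOC)c(CC=C(C)C)c2OCOC)c(OCOC)c1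
F7 | step 3 | MOM-protected enaminone (E/Z not fixed, not isolated) | COCOc1ccc(C(=CN(C)C)C(=O)c2c(O)cc(OCOC)c(CC=C(C)C)c2OCOC)c(OCOC)c1
F8 | step 3 | luteone tetra-MOM ether | CC(C)=CCc1c(OCOC)cc2occ(-c3ccc(OCOC)cc3OCOC)c(=O)c2c1OCOC
F9 | step 1 | 2-(2,4-dimethoxyphenyl)-1-(2,4,6-trihydroxyphenyl)ethanone | COc1ccc(CC(=O)c2c(O)cc(O)cc2O)c(OC)c1
F10 | step 1 | 5,7-dihydroxy-2',4'-dimethoxyisoflavone | COc1ccc(-c2coc3cc(O)cc(O)c3c2=O)c(OC)c1
F11 | step 1 | 2'-hydroxygenistein | O=c1c(-c2ccc(O)cc2O)coc2cc(O)cc(O)c12
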